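**Retrosynthetic overview**
1. Target 29 ⇐ desilylation, Wittig methylenation and late 6‑O‑angeloylation of the (E)‑2‑methyl‑enal 24.
2. The C12–C13 bond of the side chain ⇐ intermolecular aldol addition of the ethyl propanoate lithium enolate to the C12 aldehyde 17, then E1cB dehydration and redox adjustment.
3. The 6α,7β,8α‑trioxygenated ring B ⇐ 8α‑hydroxy‑7‑ketone 8 by Rubottom oxidation (6α‑O) and hydride reduction (7β‑OH).
4. Ketol 8 ⇐ exocyclic alkene 4 (allylic oxidation, directed epoxidation, hydride opening, Swern) ⇐ (+)‑sclareolide 1.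
5. No ring is formed: rings A and B and the C5, C9 and C10 centres come intact from sclareolide; only C8 is temporarily planarised and re‑set.

Assumption: the SMILES is read as the normal‑series labdane (5α‑H, 9α‑H, 10β‑CH3) 6α‑angeloyloxy‑7β,8α‑dihydroxylabda‑12(E),14‑diene, the ester being (Z)‑2‑methylbut‑2‑enoate; labdane numbering and α/β descriptors are used in all names.

**Step 1**
Reactants: 1 (+)-sclareolide
Product: 2 13,14,15,16-tetranorlabdane-8α,12-diol
Conditions: LiAlH4, THF, 0 °C to rt; H2O/NaOH work-up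
Reagents that add atoms: none
Why: Hydride reduction of the γ‑lactone to the diol touches no stereocentre, so C5, C8, C9 and C10 are carried over from sclareolide.

**Step 2**
Reactants: 2 13,14,15,16-tetranorlabdane-8α,12-diol
Product: 3 12-benzyloxy-13,14,15,16-tetranorlabdan-8α-ol
Conditions: NaH (1.1 equiv), BnBr (1.1 equiv), Bu4NI (cat.), THF/DMF, 0 °C to rt
Reagents that add atoms: benzyl bromide, BrCc1ccccc1
Why: Williamson etherification alkylates the primary alkoxide only, the hindered tertiary 8α‑hydroxyl staying free.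

**Step 3**
Reactants: 3 12-benzyloxy-13,14,15,16-tetranorlabdan-8α-ol
Product: 4 12-benzyloxy-13,14,15,16-tetranorlabd-8(17)-ene
Conditions: SOCl2, pyridine, CH2Cl2, −78 °C; chromatography on AgNO3-doped silica gel
Reagents that add atoms: none
Why: Dehydration through the chlorosulfite (E2): the equatorial 8α‑oxygen has no anti‑periplanar ring hydrogen, so a methyl hydrogen is lost and the exocyclic alkene predominates, minor endocyclic isomers being removed.

**Step 4**
Reactants: 4 12-benzyloxy-13,14,15,16-tetranorlabd-8(17)-ene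
Product: 5 12-benzyloxy-13,14,15,16-tetranorlabd-8(17)-en-7α-ol
Conditions: SeO2 (0.3 equiv), tBuOOH (3 equiv), CH2Cl2, rt
Reagents that add atoms: tert-butyl hydroperoxide, CC(C)(C)OO (its oxygen is passed on by SeO2, O=[Se]=O)
Why: SeO2 allylic oxidation (ene reaction at the axial 7α‑H, then [2,3]‑sigmatropic shift) returns the exocyclic alkene and places the hydroxyl on the α face at C7.

**Step 5**
Reactants: 5 12-benzyloxy-13,14,15,16-tetranorlabd-8(17)-en-7α-ol
Product: 6 12-benzyloxy-8α,17-epoxy-13,14,15,16-tetranorlabdan-7α-ol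
Conditions: VO(acac)2 (5 mol %), tBuOOH (1.5 equiv), CH2Cl2, 0 °C to rt
Reagents that add atoms: tert-butyl hydroperoxide, CC(C)(C)OO
Why: Hydroxyl‑directed vanadium‑catalysed epoxidation delivers oxygen syn to the 7α‑hydroxyl, which is also the open face (the β face is shielded by the axial C10 methyl), fixing the C8–O bond as α.

**Step 6**
Reactants: 6 12-benzyloxy-8α,17-epoxy-13,14,15,16-tetranorlabdan-7α-ol
Product: 7 12-benzyloxy-13,14,15,16-tetranorlabdane-7α,8α-diol
Conditions: LiAlH4, THF, 0 °C to reflux; H2O/NaOH work-up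
Reagents that add atoms: none
Why: SN2 hydride opening of the spiro‑epoxide at its primary carbon C17 gives the 8β‑methyl/8α‑hydroxyl arrangement, restoring the C8 configuration of sclareolide.

**Step 7**
Reactants: 7 12-benzyloxy-13,14,15,16-tetranorlabdane-7α,8α-diol
Product: 8 12-benzyloxy-8α-hydroxy-13,14,15,16-tetranorlabdan-7-one
Conditions: (COCl)2, DMSO, CH2Cl2, −78 °C; then Et3N, −78 °C to 0 °C
Reagents that add atoms: none
Why: Swern oxidation converts only the secondary 7‑hydroxyl, since the tertiary alcohol cannot be oxidised and no C–C cleavage occurs under these conditions.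

**Step 8**
Reactants: 8 12-benzyloxy-8α-hydroxy-13,14,15,16-tetranorlabdan-7-one
Product: 9 12-benzyloxy-7,8α-bis(trimethylsilyloxy)-13,14,15,16-tetranorlabd-6-ene
Conditions: Me3SiOTf (3 equiv), Et3N (5 equiv), CH2Cl2, 0 °C; non-aqueous work-up, used crude
Reagents that add atoms: trimethylsilyl trifluoromethanesulfonate, C[Si](C)(C)OS(=O)(=O)C(F)(F)F
Why: Soft enolisation/silylation gives a single silyl enol ether because the ketone can enolise only toward C6 (C8 is quaternary), and the tertiary hydroxyl is capped in the same operation.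

**Step 9**
Reactants: 9 12-benzyloxy-7,8α-bis(trimethylsilyloxy)-13,14,15,16-tetranorlabd-6-ene
Product: 12 12-benzyloxy-6α,8α-dihydroxy-13,14,15,16-tetranorlabdan-7-one, via 6α,7α-epoxy silyl ether 10 (not isolated), via 6α-silyloxy ketone 11 (not isolated)
Conditions: mCPBA (1.2 equiv), NaHCO3, CH2Cl2, −20 °C to 0 °C; then 1 M HCl, THF, rt
Reagents that add atoms: 3-chloroperoxybenzoic acid (mCPBA), OOC(=O)c1cccc(Cl)c1
Why: Rubottom oxidation: the peracid attacks the enol ether from the α face because the β face at C6 is blocked by the axial 4β‑ and 10β‑methyl groups, and silyl shift followed by acid hydrolysis gives the equatorial 6α‑hydroxy ketone.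

**Step 10**
Reactants: 12 12-benzyloxy-6α,8α-dihydroxy-13,14,15,16-tetranorlabdan-7-one
Product: 13 12-benzyloxy-8α-hydroxy-7-oxo-13,14,15,16-tetranorlabdan-6α-yl pivalate
Conditions: PivCl (3 equiv), DMAP (0.5 equiv), pyridine, 0 °C to 40 °C
Reagents that add atoms: pivaloyl chloride, CC(C)(C)C(=O)Cl
Why: DMAP‑catalysed acylation esterifies the only secondary hydroxyl, the tertiary 8α‑hydroxyl being inert, and the pivalate tolerates the later enolate chemistry without migrating.

**Step 11**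
Reactants: 13 12-benzyloxy-8α-hydroxy-7-oxo-13,14,15,16-tetranorlabdan-6α-yl pivalate
Product: 14 12-benzyloxy-7β,8α-dihydroxy-13,14,15,16-tetranorlabdan-6α-yl pivalate
Conditions: NaBH4, MeOH/THF, −20 °C to 0 °C
Reagents that add atoms: none
Why: Ketone reduction by a small hydride proceeds by axial attack from the α face (equatorial approach would eclipse the axial 8β‑methyl), giving the equatorial 7β‑alcohol trans to both neighbouring oxygens.

**Step 12**
Reactants: 14 12-benzyloxy-7β,8α-dihydroxy-13,14,15,16-tetranorlabdan-6α-yl pivalate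
Product: 15 12-benzyloxy-7β,8α-bis(triethylsilyloxy)-13,14,15,16-tetranorlabdan-6α-yl pivalate
Conditions: Et3SiOTf (5 equiv), 2,6-lutidine (8 equiv), CH2Cl2, 0 °C to rt
Reagents that add atoms: triethylsilyl trifluoromethanesulfonate, CC[Si](CC)(CC)OS(=O)(=O)C(F)(F)F
Why: Silyl triflate silylation is strong enough to cap both the secondary and the tertiary hydroxyl, which prevents lactol formation and oxa‑Michael closure from O8 in the side‑chain steps.

**Step 13**
Reactants: 15 12-benzyloxy-7β,8α-bis(triethylsilyloxy)-13,14,15,16-tetranorlabdan-6α-yl pivalate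
Product: 16 12-hydroxy-7β,8α-bis(triethylsilyloxy)-13,14,15,16-tetranorlabdan-6α-yl pivalate
Conditions: H2 (1 atm), Pd/C (10 %), EtOAc, rt
Reagents that add atoms: none
Why: Hydrogenolysis removes the benzyl ether at a stage without alkenes, and the non‑alcoholic solvent keeps the triethylsilyl ethers and the pivalate intact.

**Step 14**
Reactants: 16 12-hydroxy-7β,8α-bis(triethylsilyloxy)-13,14,15,16-tetranorlabdan-6α-yl pivalate
Product: 17 12-oxo-7β,8α-bis(triethylsilyloxy)-13,14,15,16-tetranorlabdan-6α-yl pivalate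
Conditions: Dess–Martin periodinane (1.5 equiv), NaHCO3, CH2Cl2, 0 °C to rt
Reagents that add atoms: none
Why: Dess–Martin oxidation gives the C12 aldehyde under buffered, non‑epimerising conditions that spare silyl ethers and the ester.

**Step 15**
Reactants: 17 12-oxo-7β,8α-bis(triethylsilyloxy)-13,14,15,16-tetranorlabdan-6α-yl pivalate; 18 ethyl propanoate
Product: 20 ethyl 12-hydroxy-6α-pivaloyloxy-7β,8α-bis(triethylsilyloxy)-15-norlabdan-14-oate (C12/C13 epimer mixture), via lithium enolate of ethyl propanoate 19 (not isolated)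
Conditions: 18 (1.6 equiv), LiN(iPr)2 (1.5 equiv), THF, −78 °C; then 17, −78 °C; aq. NH4Cl
Reagents that add atoms: none
Why: Intermolecular aldol addition of the preformed ester enolate to the unhindered aldehyde forms the C12–C13 bond faster than proton transfer or attack on the pivalate at −78 °C, and the two new stereocentres are erased in the next step.

**Step 16**
Reactants: 20 ethyl 12-hydroxy-6α-pivaloyloxy-7β,8α-bis(triethylsilyloxy)-15-norlabdan-14-oate
Product: 22 ethyl (12E)-6α-pivaloyloxy-7β,8α-bis(triethylsilyloxy)-15-norlabd-12-en-14-oate, via C12 mesylate 21 (not isolated)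
Conditions: MsCl (2 equiv), Et3N (4 equiv), CH2Cl2, 0 °C; then DBU (5 equiv), rt
Reagents that add atoms: none
Why: Mesylation followed by E1cB elimination through the ester enolate is stereoconvergent and gives the thermodynamically favoured (E)‑2‑methyl enoate from all aldol diastereomers.

**Step 17**
Reactants: 22 ethyl (12E)-6α-pivaloyloxy-7β,8α-bis(triethylsilyloxy)-15-norlabd-12-en-14-oate
Product: 23 (12E)-7β,8α-bis(triethylsilyloxy)-15-norlabd-12-ene-6α,14-diol
Conditions: iBu2AlH (8 equiv), CH2Cl2, −78 °C to 0 °C; aq. potassium sodium tartrate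
Reagents that add atoms: none
Why: Aluminium hydride 1,2‑reduction converts the enoate into the allylic alcohol and cleaves the pivalate in the same operation, leaving the alkene geometry and the silyl ethers untouched.

**Step 18**
Reactants: 23 (12E)-7β,8α-bis(triethylsilyloxy)-15-norlabd-12-ene-6α,14-diol
Product: 24 (12E)-6α-hydroxy-7β,8α-bis(triethylsilyloxy)-15-norlabd-12-en-14-al
Conditions: MnO2 (20 equiv), CH2Cl2, rt
Reagents that add atoms: none
Why: MnO2 allylic oxidation is selective for the primary allylic alcohol and leaves the hindered, non‑allylic 6α‑hydroxyl free.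

**Step 19**
Reactants: 24 (12E)-6α-hydroxy-7β,8α-bis(triethylsilyloxy)-15-norlabd-12-en-14-al; 25 angelic acid
Product: 27 (12E)-14-oxo-7β,8α-bis(triethylsilyloxy)-15-norlabd-12-en-6α-yl angelate, via angelic 2,4,6-trichlorobenzoic anhydride 26 (not isolated)
Conditions: 25 (4 equiv), 2,4,6-trichlorobenzoyl chloride (4 equiv), Et3N (8 equiv), toluene, rt; then 24, 80 °C
Reagents that add atoms: none
Why: Yamaguchi‑type mixed‑anhydride esterification run without a nucleophilic catalyst acylates the alcohol at the angeloyl carbonyl while keeping the (Z) geometry of the 2‑methylbut‑2‑enoate.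

**Step 20**
Reactants: 27 (12E)-14-oxo-7β,8α-bis(triethylsilyloxy)-15-norlabd-12-en-6α-yl angelate
Product: 28 (12E)-7β,8α-bis(triethylsilyloxy)labda-12,14-dien-6α-yl angelate
Conditions: Ph3PCH3Br (1.5 equiv), n-BuLi (1.4 equiv), THF, 0 °C; then 27, −78 °C to 0 °C
Reagents that add atoms: methyltriphenylphosphonium bromide, C[P+](c1ccccc1)(c1ccccc1)c1ccccc1.[Br-]
Why: Wittig methylenation of the enal is far faster than any attack of the ylide on the hindered ester and completes the 12E,14‑diene without touching the C12=C13 geometry.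

**Step 21**
Reactants: 28 (12E)-7β,8α-bis(triethylsilyloxy)labda-12,14-dien-6α-yl angelate
Product: 29 (12E)-7β,8α-dihydroxylabda-12,14-dien-6α-yl angelate (CNP0189082.1)
Conditions: HF·pyridine, pyridine, THF, 0 °C to rt
Reagents that add atoms: none
Why: Buffered fluoride desilylation removes both triethylsilyl ethers under weakly acidic conditions that cause neither 6→7 acyl migration, nor angelate isomerisation, nor cyclisation of the 8‑hydroxyl onto the diene.

**Compound list**
1 | (+)-sclareolide (13,14,15,16-tetranorlabdan-12,8α-olide; 5α-H, 9α-H, 8β-CH3, 10β-CH3) | O=C1C[C@H]2[C@](C)(O1)CC[C@H]3C(C)(C)CCC[C@@]32C | starting material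
2 | 13,14,15,16-tetranorlabdane-8α,12-diol | OCC[C@H]1[C@](C)(O)CC[C@H]2C(C)(C)CCC[C@@]21C | intermediate
3 | 12-benzyloxy-13,14,15,16-tetranorlabdan-8α-ol | c1ccccc1COCC[C@H]1[C@](C)(O)CC[C@H]2C(C)(C)CCC[C@@]21C | intermediate
4 | 12-benzyloxy-13,14,15,16-tetranorlabd-8(17)-ene | c1ccccc1COCC[C@H]1C(=C)CC[C@H]2C(C)(C)CCC[C@@]21C | intermediate
5 | 12-benzyloxy-13,14,15,16-tetranorlabd-8(17)-en-7α-ol | c1ccccc1COCC[C@H]1C(=C)[C@H](O)C[C@H]2C(C)(C)CCC[C@@]21C | intermediate
6 | 12-benzyloxy-8α,17-epoxy-13,14,15,16-tetranorlabdan-7α-ol | c1ccccc1COCC[C@H]1[C@@]3(CO3)[C@H](O)C[C@H]2C(C)(C)CCC[C@@]21C | intermediate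
7 | 12-benzyloxy-13,14,15,16-tetranorlabdane-7α,8α-diol | c1ccccc1COCC[C@H]1[C@](C)(O)[C@H](O)C[C@H]2C(C)(C)CCC[C@@]21C | intermediate
8 | 12-benzyloxy-8α-hydroxy-13,14,15,16-tetranorlabdan-7-one | c1ccccc1COCC[C@H]1[C@](C)(O)C(=O)C[C@H]2C(C)(C)CCC[C@@]21C | intermediate
9 | 12-benzyloxy-7,8α-bis(trimethylsilyloxy)-13,14,15,16-tetranorlabd-6-ene | c1ccccc1COCC[C@H]1[C@](C)(O[Si](C)(C)C)C(O[Si](C)(C)C)=C[C@H]2C(C)(C)CCC[C@@]21C | intermediate
10 | 12-benzyloxy-6α,7α-epoxy-7β,8α-bis(trimethylsilyloxy)-13,14,15,16-tetranorlabdane | c1ccccc1COCC[C@H]1[C@](C)(O[Si](C)(C)C)[C@]3(O[Si](C)(C)C)O[C@@H]3[C@H]2C(C)(C)CCC[C@@]21C | intermediate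
11 | 12-benzyloxy-6α,8α-bis(trimethylsilyloxy)-13,14,15,16-tetranorlabdan-7-one | c1ccccc1COCC[C@H]1[C@](C)(O[Si](C)(C)C)C(=O)[C@H](O[Si](C)(C)C)[C@H]2C(C)(C)CCC[C@@]21C | intermediate
12 | 12-benzyloxy-6α,8α-dihydroxy-13,14,15,16-tetranorlabdan-7-one | c1ccccc1COCC[C@H]1[C@](C)(O)C(=O)[C@H](O)[C@H]2C(C)(C)CCC[C@@]21C | intermediate
13 | 12-benzyloxy-8α-hydroxy-7-oxo-13,14,15,16-tetranorlabdan-6α-yl pivalate | c1ccccc1COCC[C@H]1[C@](C)(O)C(=O)[C@H](OC(=O)C(C)(C)C)[C@H]2C(C)(C)CCC[C@@]21C | intermediate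
14 | 12-benzyloxy-7β,8α-dihydroxy-13,14,15,16-tetranorlabdan-6α-yl pivalate | c1ccccc1COCC[C@H]1[C@](C)(O)[C@@H](O)[C@H](OC(=O)C(C)(C)C)[C@H]2C(C)(C)CCC[C@@]21C | intermediate
15 | 12-benzyloxy-7β,8α-bis(triethylsilyloxy)-13,14,15,16-tetranorlabdan-6α-yl pivalate | c1ccccc1COCC[C@H]1[C@](C)(O[Si](CC)(CC)CC)[C@@H](O[Si](CC)(CC)CC)[C@H](OC(=O)C(C)(C)C)[C@H]2C(C)(C)CCC[C@@]21C | intermediate
16 | 12-hydroxy-7β,8α-bis(triethylsilyloxy)-13,14,15,16-tetranorlabdan-6α-yl pivalate | OCC[C@H]1[C@](C)(O[Si](CC)(CC)CC)[C@@H](O[Si](CC)(CC)CC)[C@H](OC(=O)C(C)(C)C)[C@H]2C(C)(C)CCC[C@@]21C | intermediate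
17 | 12-oxo-7β,8α-bis(triethylsilyloxy)-13,14,15,16-tetranorlabdan-6α-yl pivalate (C12 aldehyde) | O=CC[C@H]1[C@](C)(O[Si](CC)(CC)CC)[C@@H](O[Si](CC)(CC)CC)[C@H](OC(=O)C(C)(C)C)[C@H]2C(C)(C)CCC[C@@]21C | intermediate
18 | ethyl propanoate | CCC(=O)OCC | starting material
19 | lithium enolate of ethyl propanoate | CC=C(OCC)[O-].[Li+] | intermediate
20 | ethyl 12-hydroxy-6α-pivaloyloxy-7β,8α-bis(triethylsilyloxy)-15-norlabdan-14-oate (C12/C13 epimer mixture) | CCOC(=O)C(C)C(O)C[C@H]1[C@](C)(O[Si](CC)(CC)CC)[C@@H](O[Si](CC)(CC)CC)[C@H](OC(=O)C(C)(C)C)[C@H]2C(C)(C)CCC[C@@]21C | intermediate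
21 | ethyl 12-methanesulfonyloxy-6α-pivaloyloxy-7β,8α-bis(triethylsilyloxy)-15-norlabdan-14-oate | CCOC(=O)C(C)C(OS(C)(=O)=O)C[C@H]1[C@](C)(O[Si](CC)(CC)CC)[C@@H](O[Si](CC)(CC)CC)[C@H](OC(=O)C(C)(C)C)[C@H]2C(C)(C)CCC[C@@]21C | intermediate
22 | ethyl (12E)-6α-pivaloyloxy-7β,8α-bis(triethylsilyloxy)-15-norlabd-12-en-14-oate | CCOC(=O)/C(C)=C/C[C@H]1[C@](C)(O[Si](CC)(CC)CC)[C@@H](O[Si](CC)(CC)CC)[C@H](OC(=O)C(C)(C)C)[C@H]2C(C)(C)CCC[C@@]21C | intermediate
23 | (12E)-7β,8α-bis(triethylsilyloxy)-15-norlabd-12-ene-6α,14-diol | OC/C(C)=C/C[C@H]1[C@](C)(O[Si](CC)(CC)CC)[C@@H](O[Si](CC)(CC)CC)[C@H](O)[C@H]2C(C)(C)CCC[C@@]21C | intermediate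
24 | (12E)-6α-hydroxy-7β,8α-bis(triethylsilyloxy)-15-norlabd-12-en-14-al | O=C/C(C)=C/C[C@H]1[C@](C)(O[Si](CC)(CC)CC)[C@@H](O[Si](CC)(CC)CC)[C@H](O)[C@H]2C(C)(C)CCC[C@@]21C | intermediate
25 | angelic acid ((Z)-2-methylbut-2-enoic acid) | C/C=C(/C)C(=O)O | starting material
26 | angelic 2,4,6-trichlorobenzoic anhydride | C/C=C(/C)C(=O)OC(=O)c1c(Cl)cc(Cl)cc1Cl | intermediate
27 | (12E)-14-oxo-7β,8α-bis(triethylsilyloxy)-15-norlabd-12-en-6α-yl angelate | O=C/C(C)=C/C[C@H]1[C@](C)(O[Si](CC)(CC)CC)[C@@H](O[Si](CC)(CC)CC)[C@H](OC(=O)/C(C)=C\C)[C@H]2C(C)(C)CCC[C@@]21C | intermediate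
28 | (12E)-7β,8α-bis(triethylsilyloxy)labda-12,14-dien-6α-yl angelate | C=C/C(C)=C/C[C@H]1[C@](C)(O[Si](CC)(CC)CC)[C@@H](O[Si](CC)(CC)CC)[C@H](OC(=O)/C(C)=C\C)[C@H]2C(C)(C)CCC[C@@]21C | intermediate
29 | (12E)-7β,8α-dihydroxylabda-12,14-dien-6α-yl angelate (CNP0189082.1) | C=C/C(C)=C/C[C@H]1[C@](C)(O)[C@@H](O)[C@H](OC(=O)/C(C)=C\C)[C@H]2C(C)(C)CCC[C@@]21C | target

**Totals and weak points**
Total step count: 21. Longest linear sequence: 21 steps (1 to 29); ethyl propanoate 18 and angelic acid 25 enter as commercial partners in steps 15 and 19.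

Step 4 is the first weak point: the SeO2 allylic oxidation can stall or run on to the 7‑enone. The fallback sets out from 4. The exocyclic double bond is moved into the ring with RhCl3·3H2O (cat.) in refluxing ethanol to give the trisubstituted alkene 12-benzyloxy-13,14,15,16-tetranorlabd-7-ene F1. Dihydroxylation of this alkene with OsO4 (cat.) and N‑methylmorpholine N‑oxide in acetone/water takes place on the open α face and gives the 7α,8α‑diol directly. The fallback therefore comes back to the route at 7 and replaces the allylic oxidation, epoxidation and hydride opening by an isomerisation and a syn‑dihydroxylation.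

Step 12 is the second weak point: double silylation of the crowded trans‑7β,8α‑diol may stop at the 7‑monosilyl ether. The fallback sets out from 13 and changes the order of events. The tertiary hydroxyl is silylated while C7 is still a flat carbonyl carbon (Et3SiOTf, 2,6‑lutidine, CH2Cl2), giving 12-benzyloxy-7-oxo-8α-triethylsilyloxy-13,14,15,16-tetranorlabdan-6α-yl pivalate F2. Reduction with NaBH4 as in step 11 then gives 12-benzyloxy-7β-hydroxy-8α-triethylsilyloxy-13,14,15,16-tetranorlabdan-6α-yl pivalate F3. Its remaining secondary hydroxyl is silylated with Et3SiOTf, and the fallback comes back to the route at 15.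

Step 19 is the third weak point: the 6α‑hydroxyl is flanked by the C4 methyls and the 7‑silyl ether, so the angeloyl mixed anhydride may react slowly, and forcing it risks Z‑to‑E drift to the tiglate. The fallback sets out from 24 and builds the angelate double bond on the ester instead of transferring it. The enal is first methylenated with excess Ph3P=CH2 (from Ph3PCH3Br and n‑BuLi, THF, −78 °C to 0 °C) to give the dienol (12E)-7β,8α-bis(triethylsilyloxy)labda-12,14-dien-6α-ol F4. Acylation with 2‑[bis(2,2,2‑trifluoroethoxy)phosphoryl]propanoic acid and DCC, which runs through a phosphonoketene and is little affected by hindrance, gives (12E)-7β,8α-bis(triethylsilyloxy)labda-12,14-dien-6α-yl 2-[bis(2,2,2-trifluoroethoxy)phosphoryl]propanoate F5. A Z‑selective Still–Gennari olefination of this ester with acetaldehyde (KN(SiMe3)2, 18‑crown‑6, THF, −78 °C) then gives the angelate, and the fallback comes back to the route at 28.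

**Further compounds**
F1 | step 4 | 12-benzyloxy-13,14,15,16-tetranorlabd-7-ene | c1ccccc1COCC[C@H]1C(C)=CC[C@H]2C(C)(C)CCC[C@@]21C
F2 | step 12 | 12-benzyloxy-7-oxo-8α-triethylsilyloxy-13,14,15,16-tetranorlabdan-6α-yl pivalate | c1ccccc1COCC[C@H]1[C@](C)(O[Si](CC)(CC)CC)C(=O)[C@H](OC(=O)C(C)(C)C)[C@H]2C(C)(C)CCC[C@@]21C
F3 | step 12 | 12-benzyloxy-7β-hydroxy-8α-triethylsilyloxy-13,14,15,16-tetranorlabdan-6α-yl pivalate | c1ccccc1COCC[C@H]1[C@](C)(O[Si](CC)(CC)CC)[C@@H](O)[C@H](OC(=O)C(C)(C)C)[C@H]2C(C)(C)CCC[C@@]21C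
F4 | step 19 | (12E)-7β,8α-bis(triethylsilyloxy)labda-12,14-dien-6α-ol | C=C/C(C)=C/C[C@H]1[C@](C)(O[Si](CC)(CC)CC)[C@@H](O[Si](CC)(CC)CC)[C@H](O)[C@H]2C(C)(C)CCC[C@@]21C
F5 | step 19 | (12E)-7β,8α-bis(triethylsilyloxy)labda-12,14-dien-6α-yl 2-[bis(2,2,2-trifluoroethoxy)phosphoryl]propanoate | C=C/C(C)=C/C[C@H]1[C@](C)(O[Si](CC)(CC)CC)[C@@H](O[Si](CC)(CC)CC)[C@H](OC(=O)C(C)P(=O)(OCC(F)(F)F)OCC(F)(F)F)[C@H]2C(C)(C)CCC[C@@]21C
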